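## The problem

The target 21 is a flavone (ring A the benzo ring, ring C the pyranone, ring B the 2-phenyl group) that carries a 1-methylpiperidine (ring D) on C8 through the C8–C2' bond, with a free hydroxyl on C7 and a methyl ether on C5. C2' is the only stereocenter, so nothing in the molecule can relay its configuration; it must be set as R by a reagent or catalyst and then kept. C2' is benzylic, bears the basic nitrogen and lies between two ortho oxygens (O1 and the C7 hydroxyl). Once a phenol is free, the C2'–N1' bond can therefore ionise toward an ortho-quinone methide, and heat, strong acid or strong base late in the route put the configuration at risk. The chromone of ring C is opened by hydroxide and attacked by hydride, so it cannot be present when ring D is brought to the amine oxidation level and has to be built last. The C5 methyl ether must be told apart from the C7 hydroxyl, and every bond made at C2' is made next to a di-ortho-substituted aryl group. Before ring C exists, the aryl group on C2' is a 4-methoxy-2,6-dioxygenated phenyl with a mirror plane, so either ortho oxygen can become O1 and annulation of ring C raises no regiochemical question. The ring D atoms C2', N1', C6' and C5' map onto a 2-azadiene whose C2' terminus is the aldimine carbon of a ring A benzaldehyde, and C3' and C4' map onto the alkene of an acrylate, so ring D is a [4+2] adduct once C6' is carried as a lactam carbonyl and C3' bears a removable carboxyl.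

## Retrosynthesis

**Ring C last.** In 21 the bonds O1–C2, C3–C4 and C4–C4a are cut, which leads back to the ortho-iodophenol 18, phenylacetylene 19 and a one-carbon carbonyl unit delivered under palladium catalysis. The neighbouring option, a chromone built early, fails because ring C would not survive the hydride reduction of ring D. A diketone condensation at the end would need acid and heat on a labile C2'. The iodide 18 comes from the symmetrical diphenol 17 by cutting C–I; the mirror plane of 17 means only one mono-iodide exists. The precursor has lost rings B and C, and the forward reaction must run under mild, weakly basic conditions.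

**Ring D adjusted to a lactam.** Compound 17 is traced through functional group changes that do not touch C2'. The benzyl ethers are restored (16). C6' is raised to a lactam carbonyl (15). The N-methyl group is removed (14). A carboxyl is placed on C3' (12), and it is activated as the acyl oxazolidinone 10. The C3'–carboxyl bond is the only skeletal bond involved, and it is broken in the forward sense by radical decarboxylation. Each forward step has to leave C2' alone, which holds because C2' then carries an amide nitrogen and protected phenols and cannot ionise.

**The [4+2] disconnection.** In 10 the bonds C2'–C3' and C4'–C5' are cut, giving the achiral azadiene 7 and the commercial acrylimide 8. Cuts at N1'–C2' or N1'–C6' would each need a preformed chain and a separate way of setting C2'. This cut removes ring D and both of its stereocenters in one step and leaves two flat fragments. The forward reaction must deliver regiocontrol, exo topicity and facial control together. An endo adduct formed on the same acrylate face would carry the opposite C2', so 10 has to be diastereomerically pure before the C3' carboxyl is removed.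

**The azadiene.** In 7 the O–Si bond, the N–acyl bond and the C=N bond are cut in turn, leading through the N-acyl imine 6 to the aldehyde 3 and acetyl chloride 4, with nitrogen supplied by a silylamide. The aldehyde has no alpha hydrogen, so the imine cannot tautomerise and enolisation can only occur on the acetyl side. The forward steps have to be run with exclusion of water.

**The aldehyde.** In 3 the two benzyl–oxygen bonds are cut (2) and then the methyl–oxygen bond, arriving at commercial 2,4,6-trihydroxybenzaldehyde 1. Formylation of a mixed phloroglucinol triether would give regioisomers, whereas in 1 the position para to the formyl group is unique. The forward methylation must select the 4-hydroxyl, which is the only one not chelated to the formyl oxygen.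

## Roads not taken

**Alternative 1:** The N1'–C2' bond is cut. The racemic benzylic alcohol A1, methyl N-[5-(2,6-dihydroxy-4-methoxyphenyl)-5-hydroxypentyl]carbamate, would be dehydrated by a chiral BINOL-derived phosphoric acid to an ortho-quinone methide. The tethered carbamate nitrogen would then add to C2' and give the piperidine carbamate A2.
- Merits: no phenol protection is needed, the precursor is racemic and easily made, and hydride reduction of the methyl carbamate of A2 would give 17 directly. In step count this road is clearly shorter than the chosen one.
- Weak points: the quinone methide of a phloroglucinol-type ring is so stabilised that closure outside the chiral ion pair can compete. The product A2 can re-ionise under the same acid, so its enantiomeric purity is exposed to erosion for as long as the catalyst is present. Six-membered closure by a carbamate nitrogen is also less secure than the intermolecular additions on which this catalysis rests.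
- Comparison: against the shorter sequence, the chosen plan sets C2' while the phenols are benzyl ethers and the nitrogen is an amide, a state in which C2' cannot ionise, and it does so in a reaction class with direct precedent.

**Alternative 2:** The N1'–C2' and N1'–C6' bonds are cut. A transaminase with an amine donor would convert the chloroketone A3, 5-chloro-1-[4-methoxy-2,6-bis(methoxymethoxy)phenyl]pentan-1-one, into the chiral primary amine, which displaces chloride and gives the piperidine A4.
- Merits: one operation sets C2' and closes the ring, and where an enzyme accepts the ketone the enantiomeric purity is usually excellent. The route would be shorter and would avoid decarboxylation and lactam reduction.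
- Weak points: the carbonyl of A3 is flanked by two ortho alkoxy groups, is twisted out of conjugation and is electron-rich, which is the profile of a poor transaminase substrate with an unfavourable equilibrium. The chloroketone can hydrolyse or cyclise in the buffer. The methoxymethyl groups must later be removed with acid at a benzylic amine that has ortho oxygens, and N-methylation is a further step.
- Comparison: if a suitable enzyme exists this road is better in both length and selectivity. The chosen plan offers a small-molecule catalyst whose two antipodes are available and whose substrate tolerance does not depend on protein screening.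

**Alternative 3:** The C5'–C6' and N1'–C6' bonds are cut. Rh(acac)(CO)2 with the diphosphite BIPHEPHOS under CO and H2 would hydroformylate the terminal alkene of the homoallylic carbamate A5, tert-butyl N-[(1R)-1-[2,6-bis(benzyloxy)-4-methoxyphenyl]but-3-en-1-yl]carbamate, at its end carbon. The carbamate nitrogen would condense with the new aldehyde to give the ene-carbamate A6.
- Merits: the linear-selective cyclohydrocarbonylation is robust. One hydrogenation would then saturate the ring and remove both benzyl groups, and hydride reduction of the carbamate would give 17, so the sequence after the key step is shorter than in the chosen plan.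
- Weak points: the key step creates no stereocenter. C2' has to be installed beforehand in A5 by a separate asymmetric allylation of an imine of aldehyde 3, normally with a stoichiometric auxiliary. Pressure equipment is needed, and reduction of a tert-butyl carbamate to N-methyl is slow.
- Comparison: this road is probably the more robust and is no longer. The chosen plan makes ring D and C2' in the same catalytic step from the achiral partners 7 and 8, with the absolute configuration selectable by the ligand.

Key step: step 5

Remark on the chemistry: the copper bisoxazoline catalyst is assumed to follow the square-planar chelate model of acryloyl oxazolidinones, under which the (R,R) ligand leaves the alpha Si face open. If the sense on this azadiene proves to be the reverse, the (S,S) ligand is used and nothing else changes. Compounds 1, 4, 8 and 19 are taken as commercial.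

## Route

Step 1
Reactants: 1 2,4,6-trihydroxybenzaldehyde
Product: 2 2,6-dihydroxy-4-methoxybenzaldehyde
Conditions: Me2SO4 (1.0 equiv), K2CO3 (1.0 equiv), acetone, 0 °C to rt
Reagents that add atoms: dimethyl sulfate, COS(=O)(=O)OC
Why: Williamson O-methylation: the 4-hydroxyl is the most acidic and the only one not hydrogen-bonded to the formyl oxygen, so one equivalent of base and of a hard methylating agent should take it first and favour O- over C-methylation; the symmetrical product is separated from any dimethyl ether by crystallisation.

Step 2
Reactants: 2 2,6-dihydroxy-4-methoxybenzaldehyde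
Product: 3 2,6-bis(benzyloxy)-4-methoxybenzaldehyde
Conditions: BnBr (2.5 equiv), K2CO3 (3 equiv), DMF, 60 °C
Reagents that add atoms: benzyl bromide, BrCc1ccccc1
Why: Williamson etherification; the two chelated hydroxyls are equivalent and nothing else in the molecule competes, so warm DMF with excess BnBr should carry both to the ether.

Step 3
Reactants: 3 2,6-bis(benzyloxy)-4-methoxybenzaldehyde; 4 acetyl chloride
Product: 6 (E)-N-{[2,6-bis(benzyloxy)-4-methoxyphenyl]methylidene}acetamide, via N-trimethylsilyl aldimine 5 (not isolated)
Conditions: LiN(SiMe3)2 (1.05 equiv), THF, 0 °C to rt; Me3SiCl (1.0 equiv), 0 °C; AcCl (1.0 equiv), 0 °C to rt; volatiles removed, residue taken up in dry toluene and filtered under argon, used crude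
Reagents that add atoms: lithium bis(trimethylsilyl)amide, [Li]N([Si](C)(C)C)[Si](C)(C)C
Why: Addition of the silylamide to the non-enolisable aldehyde and Peterson-type loss of silanolate should give the N-silyl aldimine 5, and N-acylation with loss of Me3SiCl then gives the N-acyl imine; Me3SiCl caps the lithium silanolate so that it does not consume acetyl chloride, and the electron-rich aryl group tempers the electrophilicity of 6 enough for it to be carried on crude.

Step 4
Reactants: 6 (E)-N-{[2,6-bis(benzyloxy)-4-methoxyphenyl]methylidene}acetamide
Product: 7 (E)-1-[2,6-bis(benzyloxy)-4-methoxyphenyl]-3-(tert-butyldimethylsilyloxy)-2-azabuta-1,3-diene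
Conditions: t-BuMe2SiOTf (1.1 equiv), Et3N (1.5 equiv), Et2O, 0 °C to rt; filtration under argon, no chromatography
Reagents that add atoms: tert-butyldimethylsilyl trifluoromethanesulfonate, CC(C)(C)[Si](C)(C)OS(=O)(=O)C(F)(F)F
Why: Soft enolisation: O-silylation of the N-acyl imine by the silyl triflate and removal of an acetyl proton by Et3N should give the silyl ketene N,O-acetal, the established entry to 3-silyloxy-2-azadienes; the aldimine side has no alpha hydrogen, so only the acetyl group can enolise, and the E imine geometry is kept.

Step 5
Reactants: 7 (E)-1-[2,6-bis(benzyloxy)-4-methoxyphenyl]-3-(tert-butyldimethylsilyloxy)-2-azabuta-1,3-diene; 8 3-acryloyl-1,3-oxazolidin-2-one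
Product: 10 (5R,6R)-6-[2,6-bis(benzyloxy)-4-methoxyphenyl]-5-(2-oxo-1,3-oxazolidine-3-carbonyl)piperidin-2-one, via silyl imidate cycloadduct 9 (not isolated)
Conditions: Cu(OTf)2 (10 mol %), (R,R)-tert-butyl bisoxazoline [2,2'-(propane-2,2-diyl)bis((4R)-4-tert-butyl-4,5-dihydrooxazole)] (11 mol %), 4 Å molecular sieves, CH2Cl2, −45 °C to rt; then MeOH, rt
Reagents that add atoms: none
Why: Divalent copper, held by the bisoxazoline, binds both carbonyl oxygens of 8 in a square-planar chelate with the acrylate s-cis, and the tert-butyl group of the (R,R) ligand covers the alpha Re face. The silyl ketene N,O-acetal carbon of 7 (C5') bonds to the beta carbon (C4') and the aldimine carbon (C2') to the alpha carbon (C3') in a concerted, asynchronous [4+2] cycloaddition that closes ring D as a six-membered ring; the closest known reaction type is the copper bisoxazoline catalysed Diels–Alder reaction of 1-aryl-3-silyloxy-2-azadienes with N-acryloyl oxazolidinones. Regiochemistry follows from the polarisation of the diene, whose nucleophilic terminus is the CH2 carbon. C3' is set by the ligand (attack on the alpha Si face, R), and C2' is set relative to it by exo topicity on the E aldimine, which places the aryl group trans to the acyl group and makes C2' R. The step needs facial and exo selectivity together, because an endo adduct formed on the same acrylate face carries the opposite C2'; 10 is therefore freed of any cis isomer by crystallisation or chromatography before the carboxyl is removed. The aldehyde-derived terminus cannot enolise, so 7 does not isomerise under the Lewis acid, and methanol then cleaves the O-silyl imidate 9 to the lactam.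

Step 6
Reactants: 10 (5R,6R)-6-[2,6-bis(benzyloxy)-4-methoxyphenyl]-5-(2-oxo-1,3-oxazolidine-3-carbonyl)piperidin-2-one
Product: 12 (2R,3R)-2-[2,6-bis(benzyloxy)-4-methoxyphenyl]-6-oxopiperidine-3-carboxylic acid, via peroxy acid 11 (not isolated)
Conditions: LiOH (2 equiv), 30% H2O2 (4 equiv), THF–H2O, 0 °C; Na2SO3; HCl to pH 2
Reagents that add atoms: hydrogen peroxide, OO
Why: Hydroperoxide attacks the exocyclic imide carbonyl selectively (standard oxazolidinone cleavage) to give the peroxy acid 11, which sulfite reduces to the acid; the lactam is inert, and epimerisation at C3' would be harmless because that center is removed in step 7 while C2' has no acidic hydrogen.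

Step 7
Reactants: 12 (2R,3R)-2-[2,6-bis(benzyloxy)-4-methoxyphenyl]-6-oxopiperidine-3-carboxylic acid
Product: 14 (6R)-6-[2,6-bis(benzyloxy)-4-methoxyphenyl]piperidin-2-one, via thiohydroxamate ester 13 (not isolated)
Conditions: N-hydroxypyridine-2-thione, DCC, DMAP (cat.), CH2Cl2, 0 °C to rt, dark; then t-BuSH (excess), tungsten lamp, rt
Reagents that add atoms: none
Why: Barton decarboxylation: DCC coupling gives the thiohydroxamate ester 13, whose photolysis releases CO2 and a secondary C3' radical that the thiol should quench faster than it can rearrange; the radical is not at C2', so the stereocenter set in step 5 is kept.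

Step 8
Reactants: 14 (6R)-6-[2,6-bis(benzyloxy)-4-methoxyphenyl]piperidin-2-one
Product: 15 (6R)-6-[2,6-bis(benzyloxy)-4-methoxyphenyl]-1-methylpiperidin-2-one
Conditions: NaH (1.1 equiv), MeI (1.2 equiv), THF, 0 °C to rt
Reagents that add atoms: iodomethane, CI
Why: N-Alkylation of the lactam anion; the N–H is by far the most acidic site, and the benzylic C2'–H is not acidic enough to be removed, so the configuration is safe.

Step 9
Reactants: 15 (6R)-6-[2,6-bis(benzyloxy)-4-methoxyphenyl]-1-methylpiperidin-2-one
Product: 16 (2R)-2-[2,6-bis(benzyloxy)-4-methoxyphenyl]-1-methylpiperidine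
Conditions: LiAlH4, THF, reflux; aqueous NaOH work-up
Reagents that add atoms: none
Why: LiAlH4 reduction of a tertiary lactam to the cyclic amine takes C6' from carbonyl to CH2; benzyl and methyl aryl ethers are inert to hydride and C2' is not involved.

Step 10
Reactants: 16 (2R)-2-[2,6-bis(benzyloxy)-4-methoxyphenyl]-1-methylpiperidine
Product: 17 5-methoxy-2-[(2R)-1-methylpiperidin-2-yl]benzene-1,3-diol
Conditions: H2 (1 atm), 10% Pd/C, MeOH–EtOAc, rt
Reagents that add atoms: none
Why: Hydrogenolysis of the two benzyl ethers over Pd/C; the C2'–N bond is also benzylic but is ring-bound and flanked by two ortho substituents, so O-debenzylation should be much the faster process, and neutral conditions at room temperature avoid quinone methide formation.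

Step 11
Reactants: 17 5-methoxy-2-[(2R)-1-methylpiperidin-2-yl]benzene-1,3-diol
Product: 18 4-iodo-5-methoxy-2-[(2R)-1-methylpiperidin-2-yl]benzene-1,3-diol
Conditions: NIS (1.0 equiv), CF3CO2H (1.1 equiv), MeCN, −30 °C to 0 °C; aqueous NaHCO3 work-up
Reagents that add atoms: N-iodosuccinimide, O=C1CCC(=O)N1I
Why: Electrophilic aromatic iodination of a phloroglucinol-type ring; the two open positions are related by the mirror plane of the aryl group, so only one mono-iodide is possible, and low temperature with exactly one equivalent of NIS limits di-iodination while CF3CO2H keeps the amine protonated and out of reach of the oxidant.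

Step 12
Reactants: 18 4-iodo-5-methoxy-2-[(2R)-1-methylpiperidin-2-yl]benzene-1,3-diol; 19 phenylacetylene
Product: 21 7-hydroxy-5-methoxy-8-[(2R)-1-methylpiperidin-2-yl]-2-phenyl-4H-chromen-4-one, via ortho-hydroxyaryl ynone 20 (not isolated)
Conditions: PdCl2(PPh3)2 (5 mol %), dppp (5 mol %), thiourea (5 mol %), CO (1 atm), Et2NH, DBU, DMF, 40 °C
Reagents that add atoms: carbon monoxide, [C-]#[O+]
Why: Carbonylative Sonogashira coupling and annulation of an ortho-iodophenol: zerovalent palladium, formed in the flask from PdCl2(PPh3)2, inserts into the C–I bond, CO insertion and coupling with the acetylide give the ynone 20, and the neighbouring phenoxide closes ring C by 6-endo addition, which the secondary amine favours over 5-exo closure by adding reversibly to the ynone first. Only the hydroxyl ortho to the ynone can cyclise, so the other becomes the C7 hydroxyl, and 40 °C spares C2'.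

## Compound list

1 | 2,4,6-trihydroxybenzaldehyde | O=Cc1c(O)cc(O)cc1O | starting material
2 | 2,6-dihydroxy-4-methoxybenzaldehyde | COc1cc(O)c(C=O)c(O)c1 | intermediate
3 | 2,6-bis(benzyloxy)-4-methoxybenzaldehyde | COc1cc(OCc2ccccc2)c(C=O)c(OCc3ccccc3)c1 | intermediate
4 | acetyl chloride | CC(Cl)=O | starting material
5 | (E)-1-[2,6-bis(benzyloxy)-4-methoxyphenyl]-N-(trimethylsilyl)methanimine | COc1cc(OCc2ccccc2)c(/C=N/[Si](C)(C)C)c(OCc3ccccc3)c1 | intermediate
6 | (E)-N-{[2,6-bis(benzyloxy)-4-methoxyphenyl]methylidene}acetamide | COc1cc(OCc2ccccc2)c(/C=N/C(C)=O)c(OCc3ccccc3)c1 | intermediate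
7 | (E)-1-[2,6-bis(benzyloxy)-4-methoxyphenyl]-3-(tert-butyldimethylsilyloxy)-2-azabuta-1,3-diene | COc1cc(OCc2ccccc2)c(/C=N/C(=C)O[Si](C)(C)C(C)(C)C)c(OCc3ccccc3)c1 | intermediate
8 | 3-acryloyl-1,3-oxazolidin-2-one | C=CC(=O)N1CCOC1=O | starting material
9 | 3-{[(2R,3R)-2-[2,6-bis(benzyloxy)-4-methoxyphenyl]-6-(tert-butyldimethylsilyloxy)-2,3,4,5-tetrahydropyridin-3-yl]carbonyl}-1,3-oxazolidin-2-one | COc1cc(OCc2ccccc2)c([C@H]3[C@H](C(=O)N4CCOC4=O)CCC(O[Si](C)(C)C(C)(C)C)=N3)c(OCc5ccccc5)c1 | intermediate
10 | (5R,6R)-6-[2,6-bis(benzyloxy)-4-methoxyphenyl]-5-(2-oxo-1,3-oxazolidine-3-carbonyl)piperidin-2-one | COc1cc(OCc2ccccc2)c([C@H]3[C@H](C(=O)N4CCOC4=O)CCC(=O)N3)c(OCc5ccccc5)c1 | intermediate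
11 | (2R,3R)-2-[2,6-bis(benzyloxy)-4-methoxyphenyl]-6-oxopiperidine-3-carboperoxoic acid | COc1cc(OCc2ccccc2)c([C@H]3[C@H](C(=O)OO)CCC(=O)N3)c(OCc4ccccc4)c1 | intermediate
12 | (2R,3R)-2-[2,6-bis(benzyloxy)-4-methoxyphenyl]-6-oxopiperidine-3-carboxylic acid | COc1cc(OCc2ccccc2)c([C@H]3[C@H](C(=O)O)CCC(=O)N3)c(OCc4ccccc4)c1 | intermediate
13 | 2-thioxopyridin-1(2H)-yl (2R,3R)-2-[2,6-bis(benzyloxy)-4-methoxyphenyl]-6-oxopiperidine-3-carboxylate | COc1cc(OCc2ccccc2)c([C@H]3[C@H](C(=O)On4ccccc4=S)CCC(=O)N3)c(OCc5ccccc5)c1 | intermediate
14 | (6R)-6-[2,6-bis(benzyloxy)-4-methoxyphenyl]piperidin-2-one | COc1cc(OCc2ccccc2)c([C@H]3CCCC(=O)N3)c(OCc4ccccc4)c1 | intermediate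
15 | (6R)-6-[2,6-bis(benzyloxy)-4-methoxyphenyl]-1-methylpiperidin-2-one | COc1cc(OCc2ccccc2)c([C@H]3CCCC(=O)N3C)c(OCc4ccccc4)c1 | intermediate
16 | (2R)-2-[2,6-bis(benzyloxy)-4-methoxyphenyl]-1-methylpiperidine | COc1cc(OCc2ccccc2)c([C@H]3CCCCN3C)c(OCc4ccccc4)c1 | intermediate
17 | 5-methoxy-2-[(2R)-1-methylpiperidin-2-yl]benzene-1,3-diol | COc1cc(O)c([C@H]2CCCCN2C)c(O)c1 | intermediate
18 | 4-iodo-5-methoxy-2-[(2R)-1-methylpiperidin-2-yl]benzene-1,3-diol | COc1cc(O)c([C@H]2CCCCN2C)c(O)c1I | intermediate
19 | phenylacetylene | C#Cc1ccccc1 | starting material
20 | 1-{2,4-dihydroxy-6-methoxy-3-[(2R)-1-methylpiperidin-2-yl]phenyl}-3-phenylprop-2-yn-1-one | COc1cc(O)c([C@H]2CCCCN2C)c(O)c1C(=O)C#Cc1ccccc1 | intermediate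
21 | 7-hydroxy-5-methoxy-8-[(2R)-1-methylpiperidin-2-yl]-2-phenyl-4H-chromen-4-one | COc1cc(O)c([C@H]2CCCCN2C)c2oc(-c3ccccc3)cc(=O)c12 | target

## Step count and risks

Total step count: 12. Longest linear sequence: 12 steps, from 1 to 21; compounds 4, 8 and 19 enter as purchased.

**Step 5 (key step).** The aldimine carbon carries a di-ortho-substituted, strongly donating aryl group. Bond formation at C2' may therefore be slow, or the reaction may turn stepwise (Michael addition, then Mannich closure through an aryl-stabilised N-acyliminium ion), with loss of exo selectivity and of enantiomeric purity. Hydrolysis of the diene by traces of water and acid is the other likely failure.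

The fallback gives up the cycloaddition and sets C2' with an auxiliary. It sets out from 3 and returns at 16.
- Condensation of 3 with (S)-tert-butanesulfinamide and Ti(OEt)4 should give (S,E)-N-{[2,6-bis(benzyloxy)-4-methoxyphenyl]methylidene}-2-methylpropane-2-sulfinamide F1.
- Addition of 4-chlorobutylmagnesium bromide in CH2Cl2 at low temperature, through the six-membered magnesium chelate, should give (S)-N-{(1R)-1-[2,6-bis(benzyloxy)-4-methoxyphenyl]-5-chloropentyl}-2-methylpropane-2-sulfinamide F2. If the auxiliary proves to direct the other way on this substrate, its antipode is used.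
- KOt-Bu in THF closes the ring to (2R)-2-[2,6-bis(benzyloxy)-4-methoxyphenyl]-1-[(S)-tert-butylsulfinyl]piperidine F3.
- HCl in MeOH removes the sulfinyl group to give (2R)-2-[2,6-bis(benzyloxy)-4-methoxyphenyl]piperidine F4.
- Reductive methylation with aqueous formaldehyde and NaBH(OAc)3 gives 16.

**Step 4.** The silyl ketene N,O-acetal may be lost by hydrolysis or desilylation during isolation, or enolisation of the crude N-acyl imine may be incomplete. Either would starve the key step of diene.

The fallback delivers the silyl group from nitrogen instead of from an external triflate. It sets out from 3 and returns at 7.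
- LiN(SiMe3)2 followed by t-BuMe2SiCl (silyl exchange on nitrogen through 5) should give (E)-1-[2,6-bis(benzyloxy)-4-methoxyphenyl]-N-(tert-butyldimethylsilyl)methanimine F5.
- Treatment of F5 with acetyl chloride and Et3N in one flask acylates nitrogen and releases t-BuMe2SiCl, which with the amine silylates the enol oxygen to give 7 without isolation of 6.

**Step 11.** Over-iodination of the very electron-rich ring to the di-iodide, and oxidation at nitrogen or at the benzylic C2'–H, are the likely failures. The free diphenol is also sensitive to air.

The fallback iodinates before the phenols are freed. It sets out from 16 and returns at 18.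
- NIS with CF3CO2H in MeCN on the less activated bis-benzyl ether should stop cleanly at (2R)-2-[2,6-bis(benzyloxy)-3-iodo-4-methoxyphenyl]-1-methylpiperidine F6.
- BCl3 with pentamethylbenzene in CH2Cl2 at −78 °C then removes the benzyl groups without touching the iodide or the methyl ether and gives 18.

**Step 12.** Oxidative addition into a di-ortho-substituted, phenoxide-bearing aryl iodide may be slow. Aminocarbonylation by Et2NH can compete with alkynylation, closure may go partly 5-exo to the aurone, and any need for stronger heating invites racemisation at C2' through the quinone methide.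

The fallback builds ring C by classical acylation chemistry without palladium. It sets out from 17, bypasses step 11 and returns at 21.
- Houben–Hoesch acylation with acetonitrile (ZnCl2, HCl, Et2O, then brief aqueous hydrolysis) should give 1-{2,4-dihydroxy-6-methoxy-3-[(2R)-1-methylpiperidin-2-yl]phenyl}ethan-1-one F7.
- Excess LiN(SiMe3)2 followed by one equivalent of benzoyl chloride C-benzoylates the ketone enolate (Baker–Venkataraman-type construction) to give 1-{2,4-dihydroxy-6-methoxy-3-[(2R)-1-methylpiperidin-2-yl]phenyl}-3-phenylpropane-1,3-dione F8.
- Cyclodehydration in AcOH with catalytic H2SO4, kept as short and cool as possible, gives 21.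

## Further compounds

F1 | step 5 | (S,E)-N-{[2,6-bis(benzyloxy)-4-methoxyphenyl]methylidene}-2-methylpropane-2-sulfinamide | CC(C)(C)[S@](=O)/N=C/c1c(OCc2ccccc2)cc(OC)cc1OCc1ccccc1
F2 | step 5 | (S)-N-{(1R)-1-[2,6-bis(benzyloxy)-4-methoxyphenyl]-5-chloropentyl}-2-methylpropane-2-sulfinamide | CC(C)(C)[S@](=O)N[C@H](CCCCCl)c1c(OCc2ccccc2)cc(OC)cc1OCc1ccccc1
F3 | step 5 | (2R)-2-[2,6-bis(benzyloxy)-4-methoxyphenyl]-1-[(S)-tert-butylsulfinyl]piperidine | CC(C)(C)[S@](=O)N1CCCC[C@@H]1c1c(OCc2ccccc2)cc(OC)cc1OCc1ccccc1
F4 | step 5 | (2R)-2-[2,6-bis(benzyloxy)-4-methoxyphenyl]piperidine | COc1cc(OCc2ccccc2)c([C@H]3CCCCN3)c(OCc4ccccc4)c1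
F5 | step 4 | (E)-1-[2,6-bis(benzyloxy)-4-methoxyphenyl]-N-(tert-butyldimethylsilyl)methanimine | COc1cc(OCc2ccccc2)c(/C=N/[Si](C)(C)C(C)(C)C)c(OCc3ccccc3)c1
F6 | step 11 | (2R)-2-[2,6-bis(benzyloxy)-3-iodo-4-methoxyphenyl]-1-methylpiperidine | COc1cc(OCc2ccccc2)c([C@H]3CCCCN3C)c(OCc4ccccc4)c1I
F7 | step 12 | 1-{2,4-dihydroxy-6-methoxy-3-[(2R)-1-methylpiperidin-2-yl]phenyl}ethan-1-one | COc1cc(O)c([C@H]2CCCCN2C)c(O)c1C(C)=O
F8 | step 12 | 1-{2,4-dihydroxy-6-methoxy-3-[(2R)-1-methylpiperidin-2-yl]phenyl}-3-phenylpropane-1,3-dione | COc1cc(O)c([C@H]2CCCCN2C)c(O)c1C(=O)CC(=O)c1ccccc1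
A1 | alternative 1 | methyl N-[5-(2,6-dihydroxy-4-methoxyphenyl)-5-hydroxypentyl]carbamate (racemic) | COC(=O)NCCCCC(O)c1c(O)cc(OC)cc1O
A2 | alternative 1 | methyl (2R)-2-(2,6-dihydroxy-4-methoxyphenyl)piperidine-1-carboxylate | COc1cc(O)c([C@H]2CCCCN2C(=O)OC)c(O)c1
A3 | alternative 2 | 5-chloro-1-[4-methoxy-2,6-bis(methoxymethoxy)phenyl]pentan-1-one | COCOc1cc(OC)cc(OCOC)c1C(=O)CCCCCl
A4 | alternative 2 | (2R)-2-[4-methoxy-2,6-bis(methoxymethoxy)phenyl]piperidine | COc1cc(OCOC)c([C@H]2CCCCN2)c(OCOC)c1
A5 | alternative 3 | tert-butyl N-[(1R)-1-[2,6-bis(benzyloxy)-4-methoxyphenyl]but-3-en-1-yl]carbamate | COc1cc(OCc2ccccc2)c([C@H](NC(=O)OC(C)(C)C)CC=C)c(OCc3ccccc3)c1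
A6 | alternative 3 | tert-butyl (2R)-2-[2,6-bis(benzyloxy)-4-methoxyphenyl]-3,4-dihydro-2H-pyridine-1-carboxylate | COc1cc(OCc2ccccc2)c([C@H]3CCC=CN3C(=O)OC(C)(C)C)c(OCc4ccccc4)c1
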